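I decide to reckon this flask by the gap left to its plateau and not by the target made, and I leave this note for whoever takes over the bench.

starting material 0.40 M; second substrate 5.00 equiv; gas 52 mM (held); time 30 h

    starting material + partner ⇌ target (K1 = 68.0 M⁻¹, k1 = 5.51 M⁻¹ h⁻¹)
    second substrate + partner → second product (k2 = 2.74 M⁻¹ h⁻¹)
    gas ⇌ partner, rate k3*(csat - [partner]) (k3 = 0.239 h⁻¹, csat = 52 mM)
    partner → decomposed reagent (k4 = 0.219 h⁻¹)

* the state of affairs at 30 h: stopped, and by what, or still going (forward and back rates have come level / it is still moving / all of the starting material has reacted)
* the target standing at 30 h, as a percentage of the starting material charged

- at the start none of partner is dissolved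
- the reaction counts as stopped when no species that holds the starting material changes by six tenths of a point or more over the second half of the time
- run time (flask): 30 h

The flask starts with starting material, second substrate and no dissolved partner, and the gas then feeds partner at 0.0124 M h⁻¹ while [partner] is still near zero. Partner's half-life against the second substrate as charged, 0.13 h, is short beside the run, so I hold [partner] at feed over summed losses, with the charges as they stand at the start, 1.53 mM. Please add no second substrate: it takes partner at 5.48 h⁻¹ against 2.20 h⁻¹ for the starting material.

With [partner] held, the target relaxes pseudo-first-order towards a plateau of 9.40 % of the charge. The closing rate, forward plus back at held partner, is 0.0894 h⁻¹, and the fraction of the gap left after a time is the exponential of minus this rate times that time. At 30 h that leaves 6.83 %, so I expect 8.76 % of target. The second half still adds 1.8 percentage points against the 0.6 points that count as stopped, so I expect it to be still moving when you come.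

The forecast says it is still moving, with 11 %, above my figure. Its ground: “The second substrate takes most of the partner, which is fed slowly by gas transfer”.

The flask gives 11.7 % of target at 30 h, and it is still moving, with [partner] at 0.00229 M, higher than the level I held. Now the same flask read at 12 h: the closing rate leaves 34.2 % of the gap, the [partner] of 0.00191 M standing there gives a plateau of 11.5 %, and together they put the target at 7.57 %, where that reading of the flask holds 7.06 %.

Its constants belong to no real substance; the flask was simulated.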